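**Retrosynthetic overview**
1. Target ⇐ one-pot acid methanolysis of its fully protected form (ring A phenol as MOM ether, ring B phenol and the C-2 hydroxyl as acetates).
2. Protected form ⇐ C(=O)–C-2 disconnection: a new nickel-catalysed enantioconvergent reductive acylation of a ring A aroyl chloride with a racemic ring B 1-chloroalkyl acetate; this step sets the 2S centre.
3. Ring A aroyl chloride ⇐ methyl 5-bromo-2,4-dihydroxybenzoate (4-O-MOM, 2-O-methyl, Stille prenylation at C-5, saponification, neutral chlorination).
4. Ring B chloro acetate ⇐ tyrosol (phenol acetylation, Dess–Martin oxidation, acetyl chloride addition to the aldehyde).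
5. No ring is built: ring A and ring B are bought as benzene rings and only decorated; the fragments are joined in the last step but one.

Assumption: the sense of induction of the new nickel step cannot be predicted, so the ligand antipode that gives the 2S ester is fixed in a pilot run (both antipodes are sold).

**Route**

Step 1
Reactants: 1 methyl 5-bromo-2,4-dihydroxybenzoate
Product: 2 methyl 5-bromo-2-hydroxy-4-(methoxymethoxy)benzoate
Conditions: MOMCl (1.1 equiv), K2CO3 (1.5 equiv), acetone, 0 °C to rt
Reagents that add atoms: chloromethyl methyl ether, COCCl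
Why: Williamson-type O-alkylation in which the 2-OH is held in a hydrogen bond to the ester carbonyl, so the more acidic, free 4-OH is alkylated selectively.

Step 2
Reactants: 2 methyl 5-bromo-2-hydroxy-4-(methoxymethoxy)benzoate
Product: 3 methyl 5-bromo-2-methoxy-4-(methoxymethoxy)benzoate
Conditions: MeI (1.5 equiv), K2CO3 (2 equiv), DMF, 40 °C
Reagents that add atoms: iodomethane, CI
Why: Williamson O-methylation of the remaining hydrogen-bonded phenol, which reacts cleanly in a polar aprotic solvent once excess MeI is used.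

Step 3
Reactants: 3 methyl 5-bromo-2-methoxy-4-(methoxymethoxy)benzoate
Product: 4 methyl 2-methoxy-4-(methoxymethoxy)-5-(3-methylbut-2-en-1-yl)benzoate
Conditions: tributyl(3-methylbut-2-en-1-yl)stannane (1.3 equiv), Pd(PPh3)4 (5 mol %), DMF, 100 °C
Reagents that add atoms: tributyl(3-methylbut-2-en-1-yl)stannane, CCCC[Sn](CCCC)(CCCC)CC=C(C)C
Why: Stille coupling (oxidative addition of the aryl bromide to zerovalent palladium, transmetalation, reductive elimination at the less hindered allyl terminus) gives the linear prenyl arene while ester and MOM ether stay inert.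

Step 4
Reactants: 4 methyl 2-methoxy-4-(methoxymethoxy)-5-(3-methylbut-2-en-1-yl)benzoate
Product: 6 2-methoxy-4-(methoxymethoxy)-5-(3-methylbut-2-en-1-yl)benzoic acid, via lithium carboxylate 5 (not isolated)
Conditions: LiOH·H2O (3 equiv), THF/MeOH/H2O 3:1:1, 50 °C; then 1 M HCl to pH 4, 0 °C
Reagents that add atoms: lithium hydroxide, [Li+].[OH-]
Why: Ester saponification by acyl–oxygen cleavage; the MOM ether and the prenyl alkene are stable to base and to brief cold acidification to pH 4.

Step 5
Reactants: 6 2-methoxy-4-(methoxymethoxy)-5-(3-methylbut-2-en-1-yl)benzoic acid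
Product: 7 2-methoxy-4-(methoxymethoxy)-5-(3-methylbut-2-en-1-yl)benzoyl chloride
Conditions: 1-chloro-N,N,2-trimethylprop-1-en-1-amine (1.2 equiv), CH2Cl2, 0 °C to rt; volatiles removed, used crude
Reagents that add atoms: Ghosez's reagent (1-chloro-N,N,2-trimethylprop-1-en-1-amine), CC(C)=C(Cl)N(C)C
Why: Acid chloride formation with an α-chloroenamine runs under neutral conditions without free HCl, so the acid-labile MOM ether and the prenyl group survive.

Step 6
Reactants: 8 tyrosol (4-(2-hydroxyethyl)phenol)
Product: 10 4-(2-hydroxyethyl)phenyl acetate, via sodium phenoxide 9 (not isolated)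
Conditions: NaOH (1.0 equiv), H2O, 0 °C; then Ac2O (1.05 equiv), 0 °C, 15 min
Reagents that add atoms: acetic anhydride, CC(=O)OC(C)=O; sodium hydroxide, [Na+].[OH-] (sodium of 9 only)
Why: Chattaway-type acetylation in which one equivalent of aqueous base ionises only the phenol, and the phenoxide is acylated far faster than the neutral primary alcohol.

Step 7
Reactants: 10 4-(2-hydroxyethyl)phenyl acetate
Product: 11 4-(2-oxoethyl)phenyl acetate
Conditions: Dess–Martin periodinane (1.2 equiv), CH2Cl2, 0 °C to rt; short silica pad, used at once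
Reagents that add atoms: none
Why: Dess–Martin oxidation takes the primary alcohol to the aldehyde under near-neutral, water-free conditions without over-oxidation or loss of the aryl acetate.

Step 8
Reactants: 11 4-(2-oxoethyl)phenyl acetate
Product: 12 racemic 4-(2-acetoxy-2-chloroethyl)phenyl acetate
Conditions: AcCl (1.2 equiv), ZnCl2 (2 mol %), CH2Cl2, −20 to 0 °C; volatiles removed, used crude
Reagents that add atoms: acetyl chloride, CC(Cl)=O
Why: Lewis-acid-catalysed addition of an acyl chloride across the aldehyde C=O (1-chloroalkyl ester formation) is fast and atom-economic, and the new centre is racemic by design.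

Step 9
Reactants: 7 2-methoxy-4-(methoxymethoxy)-5-(3-methylbut-2-en-1-yl)benzoyl chloride; 12 racemic 4-(2-acetoxy-2-chloroethyl)phenyl acetate (1.5 equiv)
Product: 13 (2S)-3-[4-(acetyloxy)phenyl]-1-[2-methoxy-4-(methoxymethoxy)-5-(3-methylbut-2-en-1-yl)phenyl]-1-oxopropan-2-yl acetate
Conditions: NiCl2(MeOCH2CH2OMe) (10 mol %), Ph-BOX [2,2'-(propane-2,2-diyl)bis(4-phenyl-4,5-dihydrooxazole)] (12 mol %; the antipode that gives the 2S ester), Mn powder (3 equiv), 3 Å MS, DMA/THF 3:7, 0 to 20 °C
Reagents that add atoms: none
Why: Proposed new method: a nickel/chiral bis(oxazoline)-catalysed enantioconvergent reductive acyl cross-coupling in which 7 adds oxidatively to zerovalent nickel to give an aroyl chloride complex of divalent nickel, monovalent nickel abstracts chlorine from either enantiomer of 12 to give a planar acetoxy-stabilised secondary radical, and radical capture followed by reductive elimination from trivalent nickel forms the C(=O)–C-2 bond on the face chosen by the ligand (Mn powder turns the cycle over), so both enantiomers of 12 converge on the 2S ester; the closest known reaction types are the nickel/bis(oxazoline) reductive coupling of acid chlorides with racemic secondary benzylic chlorides and the enantioconvergent nickel-catalysed coupling of racemic 1-haloalkyl esters with organozinc reagents, and the new element is joining an aroyl chloride to a 1-chloroalkyl ester.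

Step 10
Reactants: 13 (2S)-3-[4-(acetyloxy)phenyl]-1-[2-methoxy-4-(methoxymethoxy)-5-(3-methylbut-2-en-1-yl)phenyl]-1-oxopropan-2-yl acetate
Product: 14 Lespeflorin C3, (2S)-2-hydroxy-1-[4-hydroxy-2-methoxy-5-(3-methylbut-2-en-1-yl)phenyl]-3-(4-hydroxyphenyl)propan-1-one
Conditions: HCl (1.25 M in MeOH), 25 °C
Reagents that add atoms: none
Why: Acid-catalysed transesterification of both acetates and transacetalisation of the aryl MOM ether in methanol give global deprotection, and without base at 25 °C the C-2 centre does not enolise appreciably and the prenyl group is kept.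

**Compound list**
1 | methyl 5-bromo-2,4-dihydroxybenzoate | COC(=O)c1cc(Br)c(O)cc1O | starting material
2 | methyl 5-bromo-2-hydroxy-4-(methoxymethoxy)benzoate | COCOc1cc(O)c(cc1Br)C(=O)OC | intermediate
3 | methyl 5-bromo-2-methoxy-4-(methoxymethoxy)benzoate | COCOc1cc(OC)c(cc1Br)C(=O)OC | intermediate
4 | methyl 2-methoxy-4-(methoxymethoxy)-5-(3-methylbut-2-en-1-yl)benzoate | COCOc1cc(OC)c(cc1CC=C(C)C)C(=O)OC | intermediate
5 | lithium 2-methoxy-4-(methoxymethoxy)-5-(3-methylbut-2-en-1-yl)benzoate (lithium carboxylate, not isolated) | COCOc1cc(OC)c(cc1CC=C(C)C)C(=O)[O-].[Li+] | intermediate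
6 | 2-methoxy-4-(methoxymethoxy)-5-(3-methylbut-2-en-1-yl)benzoic acid | COCOc1cc(OC)c(cc1CC=C(C)C)C(=O)O | intermediate
7 | 2-methoxy-4-(methoxymethoxy)-5-(3-methylbut-2-en-1-yl)benzoyl chloride | COCOc1cc(OC)c(cc1CC=C(C)C)C(=O)Cl | intermediate
8 | tyrosol, 4-(2-hydroxyethyl)phenol | OCCc1ccc(O)cc1 | starting material
9 | sodium 4-(2-hydroxyethyl)phenolate (sodium phenoxide, not isolated) | OCCc1ccc([O-])cc1.[Na+] | intermediate
10 | 4-(2-hydroxyethyl)phenyl acetate | CC(=O)Oc1ccc(CCO)cc1 | intermediate
11 | 4-(2-oxoethyl)phenyl acetate | CC(=O)Oc1ccc(CC=O)cc1 | intermediate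
12 | racemic 4-(2-acetoxy-2-chloroethyl)phenyl acetate | CC(=O)OC(Cl)Cc1ccc(OC(C)=O)cc1 | intermediate
13 | (2S)-3-[4-(acetyloxy)phenyl]-1-[2-methoxy-4-(methoxymethoxy)-5-(3-methylbut-2-en-1-yl)phenyl]-1-oxopropan-2-yl acetate | COCOc1cc(OC)c(cc1CC=C(C)C)C(=O)[C@@H](OC(C)=O)Cc1ccc(OC(C)=O)cc1 | intermediate
14 | Lespeflorin C3, (2S)-2-hydroxy-1-[4-hydroxy-2-methoxy-5-(3-methylbut-2-en-1-yl)phenyl]-3-(4-hydroxyphenyl)propan-1-one | COc1cc(O)c(CC=C(C)C)cc1C(=O)[C@@H](O)Cc1ccc(O)cc1 | target

**Totals**
Total step count: 10 (steps 1–5 for ring A, steps 6–8 for ring B, steps 9 and 10 after convergence).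
Longest linear sequence: 7 steps (1, 2, 3, 4, 5, 9, 10).

**Three steps most likely to fail**

Step 9 (the proposed nickel coupling). It has no direct precedent; it may give low enantioselectivity, lose a β-hydrogen to the enol acetate, or homocouple. The fallback uses known chemistry only (Weinreb ketone synthesis, then Davis asymmetric enolate hydroxylation). It sets out from 7, with tyrosol 8 as the ring B source, and comes back to the route at 14. Acid chloride 7 is treated with N,O-dimethylhydroxylamine hydrochloride and pyridine in CH2Cl2 to give the Weinreb amide N,2-dimethoxy-4-(methoxymethoxy)-N-methyl-5-(3-methylbut-2-en-1-yl)benzamide F1. Tyrosol 8 is alkylated on the phenol (MOMCl, K2CO3, acetone) to 2-[4-(methoxymethoxy)phenyl]ethanol F2. An Appel reaction (CBr4, PPh3, CH2Cl2, 0 °C) turns this into 1-(2-bromoethyl)-4-(methoxymethoxy)benzene F3, and Mg turnings in THF give {2-[4-(methoxymethoxy)phenyl]ethyl}magnesium bromide F4. Addition of this Grignard reagent to the Weinreb amide (THF, 0 °C, NH4Cl work-up) gives the dihydrochalcone 1-[2-methoxy-4-(methoxymethoxy)-5-(3-methylbut-2-en-1-yl)phenyl]-3-[4-(methoxymethoxy)phenyl]propan-1-one F5. KN(SiMe3)2 in THF at −78 °C forms potassium (1Z)-1-[2-methoxy-4-(methoxymethoxy)-5-(3-methylbut-2-en-1-yl)phenyl]-3-[4-(methoxymethoxy)phenyl]prop-1-en-1-olate F6. This enolate is oxidised at −78 °C by (+)-[(8,8-dichlorocamphoryl)sulfonyl]oxaziridine, the antipode expected by analogy with propiophenone-type Z enolates to give the S carbinol (the other antipode is used if a pilot run shows the opposite sense), to give (2S)-2-hydroxy-1-[2-methoxy-4-(methoxymethoxy)-5-(3-methylbut-2-en-1-yl)phenyl]-3-[4-(methoxymethoxy)phenyl]propan-1-one F7. Both MOM ethers are then removed under the conditions of step 10 to reach 14.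

Step 3 (Stille prenylation). The bromide is electron-rich and flanked by the MOM ether, and a prenylstannane can also deliver the branched 1,1-dimethylallyl isomer. The fallback replaces direct prenyl transfer by allylation and olefin cross-metathesis; it sets out from 3 and comes back at 4. Stille coupling of 3 with allyltributylstannane (Pd(PPh3)4, DMF, 90 °C) has no regiochemical ambiguity and gives methyl 2-methoxy-4-(methoxymethoxy)-5-(prop-2-en-1-yl)benzoate F8. Cross-metathesis of this allyl arene in 2-methyl-2-butene (second-generation Grubbs catalyst, RuCl2(H2IMes)(PCy3)(=CHPh), 40 °C) converts allyl into prenyl.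

Step 10 (global acid methanolysis). The free ortho-prenylphenol can cyclise to a 2,2-dimethylchroman or add methanol across the alkene under protic acid, and prolonged acid could erode the C-2 centre. The fallback avoids protic acid by separating the two cleavages; it sets out from 13 and comes back at 14. Buffered guanidine/guanidinium nitrate (guanidinium nitrate, NaOMe, MeOH/CH2Cl2, 0 °C, short contact) removes both acetates by methanolysis to give (2S)-2-hydroxy-3-(4-hydroxyphenyl)-1-[2-methoxy-4-(methoxymethoxy)-5-(3-methylbut-2-en-1-yl)phenyl]propan-1-one F9. The aryl MOM ether is then cleaved with TMSOTf and 2,2'-bipyridyl in CH3CN at 0 °C followed by water, which also hydrolyses the transient silyl ethers.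

**Further compounds**
F1 | step 9 | N,2-dimethoxy-4-(methoxymethoxy)-N-methyl-5-(3-methylbut-2-en-1-yl)benzamide | COCOc1cc(OC)c(cc1CC=C(C)C)C(=O)N(C)OC
F2 | step 9 | 2-[4-(methoxymethoxy)phenyl]ethanol | COCOc1ccc(CCO)cc1
F3 | step 9 | 1-(2-bromoethyl)-4-(methoxymethoxy)benzene | COCOc1ccc(CCBr)cc1
F4 | step 9 | {2-[4-(methoxymethoxy)phenyl]ethyl}magnesium bromide | COCOc1ccc(CC[Mg]Br)cc1
F5 | step 9 | 1-[2-methoxy-4-(methoxymethoxy)-5-(3-methylbut-2-en-1-yl)phenyl]-3-[4-(methoxymethoxy)phenyl]propan-1-one | COCOc1cc(OC)c(cc1CC=C(C)C)C(=O)CCc1ccc(OCOC)cc1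
F6 | step 9 | potassium (1Z)-1-[2-methoxy-4-(methoxymethoxy)-5-(3-methylbut-2-en-1-yl)phenyl]-3-[4-(methoxymethoxy)phenyl]prop-1-en-1-olate | COCOc1cc(OC)c(cc1CC=C(C)C)/C([O-])=C/Cc1ccc(OCOC)cc1.[K+]
F7 | step 9 | (2S)-2-hydroxy-1-[2-methoxy-4-(methoxymethoxy)-5-(3-methylbut-2-en-1-yl)phenyl]-3-[4-(methoxymethoxy)phenyl]propan-1-one | COCOc1cc(OC)c(cc1CC=C(C)C)C(=O)[C@@H](O)Cc1ccc(OCOC)cc1
F8 | step 3 | methyl 2-methoxy-4-(methoxymethoxy)-5-(prop-2-en-1-yl)benzoate | COCOc1cc(OC)c(cc1CC=C)C(=O)OC
F9 | step 10 | (2S)-2-hydroxy-3-(4-hydroxyphenyl)-1-[2-methoxy-4-(methoxymethoxy)-5-(3-methylbut-2-en-1-yl)phenyl]propan-1-one | COCOc1cc(OC)c(cc1CC=C(C)C)C(=O)[C@@H](O)Cc1ccc(O)cc1
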